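**Plan**

- The chain is numbered C1 (CH2 on the catechol ring) to C7 (CH2 on the guaiacyl ring). The C3 carbonyl lies 1,3 to the C5 hydroxyl, so a silicon atom carried on the C5 oxygen can reach C3 of a C2≡C3 alkyne through a five-membered O–Si–C3–C4–C5 ring. Retrosynthetically C3=O becomes the C3–Si bond of a 1,2-oxasilolane, and that in turn an Si–H/alkyne pair.
- The alkynol is cut at C3–C4 (acetylide + terminal epoxide), at C1–C2 (benzylic chloride + ethynyl Grignard) and at C6–C7 (benzylic Grignard + epichlorohydrin).
- Forward: C6–C7 and the epoxide are made first and C1–C2 on the second arm, then the halves are joined at C3–C4 and the alcohol is O-silylated. The only ring (the oxasilolane) closes by hydrosilylation, is opened oxidatively to the β-hydroxy ketone, and the benzyl ethers are removed last.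
- The single stereocentre (C5, R) comes from (R)-epichlorohydrin; its C–O bond is never broken and no other stereocentre is formed.

Key step: step 6

Remark: chlorides 1 and 6 and ethynylmagnesium bromide (THF solution) are taken as purchasable; the three phenols travel as benzyl ethers and are freed together in the last step.

**Step 1**
Reactants: 1 4-benzyloxy-3-methoxybenzyl chloride; 2 (R)-epichlorohydrin
Product: 4 (R)-4-(4-benzyloxy-3-methoxyphenyl)-1-chlorobutan-2-ol, via 4-benzyloxy-3-methoxybenzylmagnesium chloride 3 (not isolated)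
Conditions: Mg turnings (activated, excess), 2-MeTHF, 0 °C, slow addition of 1; then added to 2 (1.2 equiv), CuI (10 mol %), THF, −40 → 0 °C; cold 1 M HCl work-up
Reagents that add atoms: none
Why: Copper-catalysed Grignard opening of an epoxide, in which the benzylic organocopper species attacks the unsubstituted oxirane carbon of 2 faster than it displaces the primary chloride, so the C–O bond at the stereocentre is untouched and the R configuration is carried over.

**Step 2**
Reactants: 4 (R)-4-(4-benzyloxy-3-methoxyphenyl)-1-chlorobutan-2-ol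
Product: 5 (R)-2-[2-(4-benzyloxy-3-methoxyphenyl)ethyl]oxirane
Conditions: NaOH (2 M aq), THF, 0 °C → rt
Reagents that add atoms: none
Why: Intramolecular Williamson etherification (3-exo-tet) of the chlorohydrin alkoxide onto the neighbouring CH2Cl closes the oxirane with the oxygen staying on the stereocentre, so the configuration is retained.

**Step 3**
Reactants: 6 3,4-bis(benzyloxy)benzyl chloride; 7 ethynylmagnesium bromide
Product: 8 3-[3,4-bis(benzyloxy)phenyl]prop-1-yne
Conditions: 7 (0.5 M in THF, 3 equiv), CuCl (10 mol %), THF, 0 → 50 °C; aq. NH4Cl work-up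
Reagents that add atoms: none
Why: Copper-catalysed sp–sp3 coupling of an alkynyl Grignard reagent with a reactive benzylic chloride forms C1–C2; the excess of acetylide should suppress double benzylation and the near-neutral work-up should avoid propargyl-to-allenyl isomerisation.

**Step 4**
Reactants: 8 3-[3,4-bis(benzyloxy)phenyl]prop-1-yne; 5 (R)-2-[2-(4-benzyloxy-3-methoxyphenyl)ethyl]oxirane
Product: 10 (R)-1-(4-benzyloxy-3-methoxyphenyl)-7-[3,4-bis(benzyloxy)phenyl]hept-5-yn-3-ol, via lithium 3-[3,4-bis(benzyloxy)phenyl]prop-1-yn-1-ide 9 (not isolated)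
Conditions: 8 (1.5 equiv), n-BuLi (1.45 equiv), THF, −78 °C; BF3·OEt2 (1.5 equiv), −78 °C; then 5 (1.0 equiv), −78 °C; H2O quench at −78 °C
Reagents that add atoms: none
Why: Yamaguchi–Hirao alkynylation, in which the lithium acetylide/BF3 pair opens the Lewis-acid-activated terminal epoxide at its CH2 carbon at −78 °C, forming C3–C4 without touching the C5–O bond, so the R centre is carried over unchanged.

**Step 5**
Reactants: 10 (R)-1-(4-benzyloxy-3-methoxyphenyl)-7-[3,4-bis(benzyloxy)phenyl]hept-5-yn-3-ol; 11 1,1,3,3-tetramethyldisilazane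
Product: 12 (R)-{[1-(4-benzyloxy-3-methoxyphenyl)-7-[3,4-bis(benzyloxy)phenyl]hept-5-yn-3-yl]oxy}dimethylsilane
Conditions: 11 (2 equiv), neat, rt → 50 °C; volatiles removed under high vacuum; crude silyl ether taken on under Ar
Reagents that add atoms: none
Why: O-Silylation of a secondary alcohol by a disilazane (silyl transfer from N to O, driven by loss of ammonia) needs neither acid nor strong base, so the skipped aryl alkyne is not isomerised and the stereocentre is unaffected.

**Step 6**
Reactants: 12 (R)-{[1-(4-benzyloxy-3-methoxyphenyl)-7-[3,4-bis(benzyloxy)phenyl]hept-5-yn-3-yl]oxy}dimethylsilane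
Product: 13 (3E,5R)-5-[2-(4-benzyloxy-3-methoxyphenyl)ethyl]-3-{2-[3,4-bis(benzyloxy)phenyl]ethylidene}-2,2-dimethyl-1,2-oxasilolane
Conditions: Pt(dvds) (Karstedt catalyst, 1 mol % Pt), THF (0.05 M), rt → 40 °C
Reagents that add atoms: none
Why: The Si–H bond adds oxidatively to Pt(0), the tethered C2≡C3 triple bond coordinates and inserts in a syn sense (H to C2, Pt at C3), and reductive elimination forms the C3–Si bond (Chalk–Harrod cycle). The closest known reaction type is the platinum-catalysed intramolecular hydrosilylation of homopropargylic hydrodimethylsilyl ethers to 3-alkylidene-1,2-oxasilolanes. The one ring formed (O–Si–C3–C4–C5) closes in the 5-exo-dig mode. No stereocentre is created, C5 is a spectator, and the syn addition fixes the exocyclic alkene as E, a geometry that is erased in the next step. The selectivity required is regiochemical (silicon to C3, not C2) and it is secured by the two-atom O–Si tether, because a syn addition in the endo sense would have to place a trans double bond in a six-membered ring. Dilution should hold back intermolecular hydrosilylation, and the benzyl ethers, the aryl methyl ether and the C1 methylene are expected to be inert to Pt(0) at this temperature.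

**Step 7**
Reactants: 13 (3E,5R)-5-[2-(4-benzyloxy-3-methoxyphenyl)ethyl]-3-{2-[3,4-bis(benzyloxy)phenyl]ethylidene}-2,2-dimethyl-1,2-oxasilolane
Product: 14 (R)-7-(4-benzyloxy-3-methoxyphenyl)-1-[3,4-bis(benzyloxy)phenyl]-5-hydroxyheptan-3-one
Conditions: 30 % aq. H2O2 (10 equiv), KF (3 equiv), KHCO3 (3 equiv), THF/MeOH 1:1, 0 °C → rt; aq. Na2S2O3 work-up
Reagents that add atoms: hydrogen peroxide, OO
Why: Tamao–Kumada oxidation, in which the alkoxy-substituted silicon is activated by fluoride, the vinyl C3–Si bond migrates to peroxide oxygen and hydrolysis releases the C3 enol (which tautomerises to the ketone) together with the C5 hydroxyl, under bicarbonate buffering mild enough to spare the β-hydroxy ketone from retro-aldol cleavage or dehydration.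

**Step 8**
Reactants: 14 (R)-7-(4-benzyloxy-3-methoxyphenyl)-1-[3,4-bis(benzyloxy)phenyl]-5-hydroxyheptan-3-one
Product: 15 (R)-1-(3,4-dihydroxyphenyl)-5-hydroxy-7-(4-hydroxy-3-methoxyphenyl)heptan-3-one
Conditions: H2 (1 atm), 10 % Pd/C, degassed EtOAc/EtOH, rt; filtration and concentration under Ar
Reagents that add atoms: none
Why: Catalytic hydrogenolysis of the three benzyl aryl ethers releases toluene and the free phenols, while the saturated ketone, the secondary alcohol and the aryl methyl ether should be inert under these conditions, so C5 is not affected.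

**Compound list**

1 | 4-benzyloxy-3-methoxybenzyl chloride | COc1cc(CCl)ccc1OCc1ccccc1 | starting material
2 | (R)-epichlorohydrin | ClC[C@H]1CO1 | starting material
3 | 4-benzyloxy-3-methoxybenzylmagnesium chloride | COc1cc(C[Mg]Cl)ccc1OCc1ccccc1 | intermediate
4 | (R)-4-(4-benzyloxy-3-methoxyphenyl)-1-chlorobutan-2-ol | COc1cc(CC[C@@H](O)CCl)ccc1OCc1ccccc1 | intermediate
5 | (R)-2-[2-(4-benzyloxy-3-methoxyphenyl)ethyl]oxirane | COc1cc(CC[C@@H]2CO2)ccc1OCc1ccccc1 | intermediate
6 | 3,4-bis(benzyloxy)benzyl chloride | ClCc1ccc(OCc2ccccc2)c(OCc2ccccc2)c1 | starting material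
7 | ethynylmagnesium bromide | C#C[Mg]Br | starting material
8 | 3-[3,4-bis(benzyloxy)phenyl]prop-1-yne | C#CCc1ccc(OCc2ccccc2)c(OCc2ccccc2)c1 | intermediate
9 | lithium 3-[3,4-bis(benzyloxy)phenyl]prop-1-yn-1-ide | [Li]C#CCc1ccc(OCc2ccccc2)c(OCc2ccccc2)c1 | intermediate
10 | (R)-1-(4-benzyloxy-3-methoxyphenyl)-7-[3,4-bis(benzyloxy)phenyl]hept-5-yn-3-ol | COc1cc(CC[C@@H](O)CC#CCc2ccc(OCc3ccccc3)c(OCc3ccccc3)c2)ccc1OCc1ccccc1 | intermediate
11 | 1,1,3,3-tetramethyldisilazane | C[SiH](C)N[SiH](C)C | starting material
12 | (R)-{[1-(4-benzyloxy-3-methoxyphenyl)-7-[3,4-bis(benzyloxy)phenyl]hept-5-yn-3-yl]oxy}dimethylsilane | C[SiH](C)O[C@H](CCc1ccc(OCc2ccccc2)c(OC)c1)CC#CCc1ccc(OCc2ccccc2)c(OCc2ccccc2)c1 | intermediate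
13 | (3E,5R)-5-[2-(4-benzyloxy-3-methoxyphenyl)ethyl]-3-{2-[3,4-bis(benzyloxy)phenyl]ethylidene}-2,2-dimethyl-1,2-oxasilolane | C[Si]1(C)O[C@H](CCc2ccc(OCc3ccccc3)c(OC)c2)C/C1=C\Cc1ccc(OCc2ccccc2)c(OCc2ccccc2)c1 | intermediate
14 | (R)-7-(4-benzyloxy-3-methoxyphenyl)-1-[3,4-bis(benzyloxy)phenyl]-5-hydroxyheptan-3-one | COc1cc(CC[C@@H](O)CC(=O)CCc2ccc(OCc3ccccc3)c(OCc3ccccc3)c2)ccc1OCc1ccccc1 | intermediate
15 | (R)-1-(3,4-dihydroxyphenyl)-5-hydroxy-7-(4-hydroxy-3-methoxyphenyl)heptan-3-one | COc1cc(CC[C@@H](O)CC(=O)CCc2ccc(O)c(O)c2)ccc1O | target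

**Totals**

Total step count: 8. Longest linear sequence: 7 steps (1, 2, 4, 5, 6, 7, 8); step 3 is a one-step side branch.

**Steps most likely to fail**

Step 6. Intermolecular Si–H addition and siloxane redistribution may outrun the ring closure, or the moisture-sensitive Si–H ether may hydrolyse before the catalyst acts, so that alkynol 10 or oligomers are obtained. The fallback keeps oxygen-tethered delivery to C3 but replaces silicon by a carbonate. It sets out from 10: acylation with Boc2O and catalytic DMAP in MeCN would give tert-butyl carbonate F1. A cationic gold(I) catalyst (Ph3PAuNTf2, CH2Cl2, rt) should then induce 6-exo-dig attack of the carbonate carbonyl oxygen on C3 with loss of isobutene, giving cyclic enol carbonate F2. Cold aqueous LiOH in THF followed by buffered acidification would open the carbonate, release CO2 and deliver the β-hydroxy ketone, so the route is rejoined at 14.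

Step 4. The BF3-activated epoxide may be captured by the electron-rich guaiacyl ring (Friedel–Crafts closure) or rearrange, and the lithiated skipped alkyne may drift towards allenyl species, so that the alkynylation is eroded. The fallback reverses the order of the two alkyne bond formations and avoids the Lewis acid. It sets out from epoxide 5: lithium acetylide–ethylenediamine complex in DMSO at rt would give terminal homopropargylic alcohol F3. Double deprotonation with EtMgBr (2.2 equiv, THF) and CuCl-catalysed coupling of the resulting alkynyl Grignard with chloride 6 at 50 °C, followed by dilute HCl work-up, would return the route at 10; alkyne 8 and step 3 are then not needed.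

Step 1. Wurtz homocoupling may dominate during magnesium insertion into the electron-rich benzylic chloride, and displacement at the C–Cl end of epichlorohydrin may compete with epoxide opening. The fallback uses 1 as the electrophile and takes the stereocentre from a catalyst. It sets out from 1: allylmagnesium chloride (THF, 0 °C) would give 4-(4-benzyloxy-3-methoxyphenyl)but-1-ene F4, and mCPBA (CH2Cl2, NaHCO3) would give racemic 2-[2-(4-benzyloxy-3-methoxyphenyl)ethyl]oxirane F5. Hydrolytic kinetic resolution with (R,R)-(salen)Co(III)OAc and 0.55 equiv of water, the catalyst enantiomer expected to hydrolyse the S epoxide of alkyl oxiranes, would remove that enantiomer as its diol and leave the R epoxide, so the route is rejoined at 5 (steps 1 and 2 bypassed).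

**Further compounds**

F1 | step 6 | tert-butyl (R)-1-(4-benzyloxy-3-methoxyphenyl)-7-[3,4-bis(benzyloxy)phenyl]hept-5-yn-3-yl carbonate | COc1cc(CC[C@@H](OC(=O)OC(C)(C)C)CC#CCc2ccc(OCc3ccccc3)c(OCc3ccccc3)c2)ccc1OCc1ccccc1
F2 | step 6 | (4Z,6R)-6-[2-(4-benzyloxy-3-methoxyphenyl)ethyl]-4-{2-[3,4-bis(benzyloxy)phenyl]ethylidene}-1,3-dioxan-2-one | O=C1O[C@H](CCc2ccc(OCc3ccccc3)c(OC)c2)C/C(=C/Cc2ccc(OCc3ccccc3)c(OCc3ccccc3)c2)O1
F3 | step 4 | (R)-1-(4-benzyloxy-3-methoxyphenyl)hex-5-yn-3-ol | COc1cc(CC[C@@H](O)CC#C)ccc1OCc1ccccc1
F4 | step 1 | 4-(4-benzyloxy-3-methoxyphenyl)but-1-ene | COc1cc(CCC=C)ccc1OCc1ccccc1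
F5 | step 1 | racemic 2-[2-(4-benzyloxy-3-methoxyphenyl)ethyl]oxirane | COc1cc(CCC2CO2)ccc1OCc1ccccc1
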